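**Retrosynthetic overview**

1. Target 16 is all-E (3R,6R,3′R,6′R)-ε,ε-carotene-3,3′-diol (lactucaxanthin); it is cut at C11=C12 and C11′=C12′ into two C15 phosphonium salts 12 and the C10 trienedial 6 (two-directional Wittig).
2. 6 ⇒ furan 1 (key step): singlet-oxygen [4+2] destroys the furan aromaticity, Me2S unmasks (Z)-but-2-enedial, and Ph3P=C(Me)CHO olefinates both ends in the same flask.
3. 12 ⇒ C15 diol 11 (PPh3·HBr) ⇒ 3-oxo ester 9; an (S)-CBS reduction sets C3, DIBAL-H reduces the ester.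
4. 9 ⇒ dienoate 8 (ring allylic C–H oxidation) ⇒ (R)-α-ionone 7 (HWE); C6 comes from the chiral pool.
5. Rings: none is formed; both cyclohexene rings arrive intact with 7 and only the polyene is built.

Assumption: (R)-(+)-α-ionone is bought as enantiopure chiral-pool material (≥98% ee).

**Route**

Step 1
Reactants: 1 furan
Product: 6 (2E,4E,6E)-2,7-dimethylocta-2,4,6-trienedial (C10 dial), via furan endoperoxide 2 (not isolated), via (Z)-but-2-enedial 3 (not isolated), via mono-olefinated dienedial 4 (not isolated), via (4Z)-trienedial 5 (not isolated)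
Conditions: O2, TPP (0.1 mol%), hν (vis), CH2Cl2, −78 °C; Me2S (1.2 equiv), −78 → −20 °C (until peroxide-free); Ph3P=C(Me)CHO (2.1 equiv), −20 → 35 °C, 12 h; I2 (2 mol%), rt, daylight; crystallise
Reagents that add atoms: 2-(triphenylphosphoranylidene)propanal, CC(C=O)=P(c1ccccc1)(c1ccccc1)c1ccccc1
Why: Proposed new method: singlet oxygen adds [4+2] across C2/C5 of furan (breaking the aromatic sextet) to endoperoxide 2, Me2S reduces the O–O bond so that 2 collapses to (Z)-but-2-enedial 3, the stabilised formyl ylide then olefinates both enal carbonyls E-selectively (the α-methyl-enal CHO groups it creates are too deactivated to react again) and I2/light equilibrates the 4Z bond of 5 to the crystalline all-E dial 6; the closest known reaction types are the photooxygenation–Me2S unmasking of furans to cis-ene-dicarbonyls and the Wittig formyl-olefination of dialdehydes, and the oxygen taken from O2 leaves as Ph3P=O, so only the ylide adds atoms to 6.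

Step 2
Reactants: 7 (R)-α-ionone
Product: 8 ethyl (2E,4E)-3-methyl-5-[(1R)-2,6,6-trimethylcyclohex-2-en-1-yl]penta-2,4-dienoate
Conditions: (EtO)2P(O)CH2CO2Et (1.3 equiv), NaH (1.25 equiv), THF, 0 °C → rt; silica (removes minor 2Z isomer)
Reagents that add atoms: triethyl phosphonoacetate, CCOC(=O)CP(=O)(OCC)OCC
Why: Horner–Wadsworth–Emmons olefination of the methyl ketone by the preformed sodium phosphonate gives mainly the 2E dienoate (roughly 4:1 expected) and, with no free base present, the γ C–H at the ring stereocentre is not touched, so (R) is carried through from 7.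

Step 3
Reactants: 8 ethyl (2E,4E)-3-methyl-5-[(1R)-2,6,6-trimethylcyclohex-2-en-1-yl]penta-2,4-dienoate
Product: 9 ethyl (2E,4E)-3-methyl-5-[(1R)-2,6,6-trimethyl-4-oxocyclohex-2-en-1-yl]penta-2,4-dienoate
Conditions: Rh2(cap)4 (1 mol%), t-BuOOH (70% aq., 5 equiv), DCE, 40 °C
Reagents that add atoms: tert-butyl hydroperoxide, CC(C)(C)OO
Why: Rh2(cap)4/TBHP allylic C–H oxidation turns the only unhindered ring allylic CH2 into the enone carbonyl under neutral conditions, the doubly allylic C1–H being shielded by the gem-dimethyl group (the same site selectivity is known for TBHP oxidations of α-ionone), so the existing stereocentre is kept.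

Step 4
Reactants: 9 ethyl (2E,4E)-3-methyl-5-[(1R)-2,6,6-trimethyl-4-oxocyclohex-2-en-1-yl]penta-2,4-dienoate
Product: 11 (1R,4R)-4-[(1E,3E)-5-hydroxy-3-methylpenta-1,3-dien-1-yl]-3,5,5-trimethylcyclohex-2-en-1-ol (C15 diol), via hydroxy ester 10 (not isolated)
Conditions: (S)-Me-CBS (20 mol%), catecholborane (1.5 equiv), toluene, −78 → −40 °C; then DIBAL-H (4 equiv), −78 → −20 °C; aq. Rochelle salt; silica
Reagents that add atoms: none
Why: Corey–Bakshi–Shibata reduction in which the (S)-oxazaborolidine delivers hydride from catecholborane to the enone carbonyl with the alkene arm as the large group, giving the (R) carbinol (carotenoid C3, trans to the side chain) under catalyst control, after which DIBAL-H added to the same flask reduces the dienoate ester 1,2 to the primary allylic alcohol without touching the new stereocentre.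

Step 5
Reactants: 11 (1R,4R)-4-[(1E,3E)-5-hydroxy-3-methylpenta-1,3-dien-1-yl]-3,5,5-trimethylcyclohex-2-en-1-ol
Product: 12 {(2E,4E)-5-[(1R,4R)-4-hydroxy-2,6,6-trimethylcyclohex-2-en-1-yl]-3-methylpenta-2,4-dien-1-yl}triphenylphosphonium bromide
Conditions: PPh3·HBr (1.0 equiv), CH2Cl2, 0 °C → rt; precipitate with EtOAc
Reagents that add atoms: triphenylphosphine hydrobromide, [Br-].[PH+](c1ccccc1)(c1ccccc1)c1ccccc1
Why: SN1-type phosphonium salt formation in which HBr ionises only the primary dienylic alcohol to a pentadienyl cation that PPh3 captures at the terminal carbon (the standard C15 Wittig salt synthesis), while the less ionisable secondary ring allylic alcohol and both stereocentres stay intact at 0 °C in an aprotic solvent.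

Step 6
Reactants: 12 {(2E,4E)-5-[(1R,4R)-4-hydroxy-2,6,6-trimethylcyclohex-2-en-1-yl]-3-methylpenta-2,4-dien-1-yl}triphenylphosphonium bromide (2.1 equiv), 6 (2E,4E,6E)-2,7-dimethylocta-2,4,6-trienedial
Product: 16 (3R,6R,3′R,6′R)-ε,ε-carotene-3,3′-diol (lactucaxanthin, all-E), via C15 ylide 13 (not isolated), via C25 apo-aldehyde 14 (not isolated), via 11-cis isomer 15 (not isolated)
Conditions: NaOMe (2.3 equiv), MeOH/CH2Cl2, −10 °C → rt; then EtOH, reflux, 3 h (Z→E); crystallise
Reagents that add atoms: none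
Why: Two-directional Wittig olefination of the C10 dial by two equivalents of the ylide (the classical C15 + C10 + C15 carotenoid coupling, free hydroxyls tolerated) forms C11=C12 and C11′=C12′, and heating equilibrates any 11Z bonds to the thermodynamically preferred all-E polyene without affecting the four stereocentres.

**Compound list**

1 | furan | c1ccoc1 | starting material
2 | 2,3,7-trioxabicyclo[2.2.1]hept-5-ene (furan endoperoxide, meso) | C1=C[C@H]2OO[C@@H]1O2 | intermediate
3 | (2Z)-but-2-enedial | O=C/C=C\C=O | intermediate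
4 | (2E,4Z)-2-methylhexa-2,4-dienedial | O=C/C(C)=C/C=C\C=O | intermediate
5 | (2E,4Z,6E)-2,7-dimethylocta-2,4,6-trienedial | O=C/C(C)=C/C=C\C=C(/C)C=O | intermediate
6 | (2E,4E,6E)-2,7-dimethylocta-2,4,6-trienedial | O=C/C(C)=C/C=C/C=C(\C)C=O | intermediate
7 | (R)-α-ionone, (3E)-4-[(1R)-2,6,6-trimethylcyclohex-2-en-1-yl]but-3-en-2-one | CC(=O)/C=C/[C@H]1C(C)=CCCC1(C)C | starting material
8 | ethyl (2E,4E)-3-methyl-5-[(1R)-2,6,6-trimethylcyclohex-2-en-1-yl]penta-2,4-dienoate | CCOC(=O)/C=C(C)/C=C/[C@H]1C(C)=CCCC1(C)C | intermediate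
9 | ethyl (2E,4E)-3-methyl-5-[(1R)-2,6,6-trimethyl-4-oxocyclohex-2-en-1-yl]penta-2,4-dienoate | CCOC(=O)/C=C(C)/C=C/[C@H]1C(C)=CC(=O)CC1(C)C | intermediate
10 | ethyl (2E,4E)-5-[(1R,4R)-4-hydroxy-2,6,6-trimethylcyclohex-2-en-1-yl]-3-methylpenta-2,4-dienoate | CCOC(=O)/C=C(C)/C=C/[C@H]1C(C)=C[C@H](O)CC1(C)C | intermediate
11 | (1R,4R)-4-[(1E,3E)-5-hydroxy-3-methylpenta-1,3-dien-1-yl]-3,5,5-trimethylcyclohex-2-en-1-ol | OC/C=C(C)/C=C/[C@H]1C(C)=C[C@H](O)CC1(C)C | intermediate
12 | {(2E,4E)-5-[(1R,4R)-4-hydroxy-2,6,6-trimethylcyclohex-2-en-1-yl]-3-methylpenta-2,4-dien-1-yl}triphenylphosphonium bromide | [Br-].C(/C=C(C)/C=C/[C@H]1C(C)=C[C@H](O)CC1(C)C)[P+](c1ccccc1)(c1ccccc1)c1ccccc1 | intermediate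
13 | {(2E,4E)-5-[(1R,4R)-4-hydroxy-2,6,6-trimethylcyclohex-2-en-1-yl]-3-methylpenta-2,4-dien-1-ylidene}triphenylphosphorane | C(/C=C(C)/C=C/[C@H]1C(C)=C[C@H](O)CC1(C)C)=P(c1ccccc1)(c1ccccc1)c1ccccc1 | intermediate
14 | (2E,4E,6E,8E,10E,12E)-13-[(1R,4R)-4-hydroxy-2,6,6-trimethylcyclohex-2-en-1-yl]-2,7,11-trimethyltrideca-2,4,6,8,10,12-hexaenal | O=C/C(C)=C/C=C/C=C(C)/C=C/C=C(C)/C=C/[C@H]1C(C)=C[C@H](O)CC1(C)C | intermediate
15 | (11Z)-(3R,6R,3′R,6′R)-ε,ε-carotene-3,3′-diol (representative 11-cis isomer) | CC1=C[C@H](O)CC(C)(C)[C@H]1\C=C\C(C)=C\C=C/C(C)=C/C=C/C=C(C)/C=C/C=C(C)/C=C/[C@H]1C(C)=C[C@H](O)CC1(C)C | intermediate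
16 | (3R,6R,3′R,6′R)-ε,ε-carotene-3,3′-diol, all-E (lactucaxanthin) | CC1=C[C@H](O)CC(C)(C)[C@H]1/C=C/C(C)=C/C=C/C(C)=C/C=C/C=C(C)/C=C/C=C(C)/C=C/[C@H]1C(C)=C[C@H](O)CC1(C)C | target

**Step count and risks**

Total steps: 6. Longest linear sequence: 5 steps (7 → 8 → 9 → 11 → 12 → 16); the furan arm is 2 steps (1 → 6 → 16).

Most likely to fail:

Step 1. Base-induced Kornblum–DeLaMare rearrangement of 2 to the hydroxybutenolide, polymerisation of 3, or a sluggish ylide could all defeat the one-pot. The fallback leaves the Wittig logic for acetal/enol-ether chemistry. It sets out from furan 1: Br2/MeOH/Na2CO3 at −40 °C gives 2,5-dimethoxy-2,5-dihydrofuran F1; MeOH, HC(OMe)3 and cat. TsOH open it to (E)-1,1,4,4-tetramethoxybut-2-ene F2; BF3·OEt2-catalysed Müller–Cunradi–Pieroh condensation with 2 equiv of 1-methoxyprop-1-ene gives (E)-1,1,3,6,8,8-hexamethoxy-2,7-dimethyloct-4-ene F3; aq. AcOH/NaOAc at 90 °C (acetal hydrolysis and double β-elimination of MeOH) comes back to the route at dial 6.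

Step 4. The CBS reduction may be slow on this hindered enone or mismatched with the ring substituent, giving poor dr at C3. The fallback gives up catalyst control and corrects the wrong epimer by inversion. It sets out from 9: NaBH4/CeCl3 (MeOH, −40 °C) gives 10 together with its carbinol epimer, ethyl (2E,4E)-5-[(1R,4S)-4-hydroxy-2,6,6-trimethylcyclohex-2-en-1-yl]-3-methylpenta-2,4-dienoate F4; after separation, F4 is inverted under Mitsunobu conditions (PhCO2H, PPh3, DIAD, THF, 0 °C) to ethyl (2E,4E)-5-[(1R,4R)-4-(benzoyloxy)-2,6,6-trimethylcyclohex-2-en-1-yl]-3-methylpenta-2,4-dienoate F5; DIBAL-H on pooled 10 and F5 cleaves the benzoate and reduces the ethyl ester, coming back at diol 11.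

Step 5. The ring allylic alcohol may ionise under HBr (C3 epimerisation, a ring phosphonium salt, or retro-type elimination next to C6). The fallback reverses the polarity of the last olefination so that the C15 unit never meets acid. It sets out from 11 and 6: TEMPO (10 mol%)/PhI(OAc)2 in CH2Cl2 oxidises only the primary alcohol of 11 to (2E,4E)-5-[(1R,4R)-4-hydroxy-2,6,6-trimethylcyclohex-2-en-1-yl]-3-methylpenta-2,4-dienal F6; NaBH4 reduces 6 to (2E,4E,6E)-2,7-dimethylocta-2,4,6-triene-1,8-diol F7, and PPh3·HBr (2 equiv) converts it into [(2E,4E,6E)-2,7-dimethylocta-2,4,6-triene-1,8-diyl]bis(triphenylphosphonium) dibromide F8; NaOMe-mediated double Wittig of F8 with 2 equiv of F6, followed by the same thermal Z→E equilibration, comes back at target 16.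

**Further compounds**

F1 | step 1 | 2,5-dimethoxy-2,5-dihydrofuran (cis/trans mixture) | COC1C=CC(OC)O1
F2 | step 1 | (E)-1,1,4,4-tetramethoxybut-2-ene | COC(OC)/C=C/C(OC)OC
F3 | step 1 | (E)-1,1,3,6,8,8-hexamethoxy-2,7-dimethyloct-4-ene (diastereomer mixture) | COC(OC)C(C)C(OC)/C=C/C(OC)C(C)C(OC)OC
F4 | step 4 | ethyl (2E,4E)-5-[(1R,4S)-4-hydroxy-2,6,6-trimethylcyclohex-2-en-1-yl]-3-methylpenta-2,4-dienoate | CCOC(=O)/C=C(C)/C=C/[C@H]1C(C)=C[C@@H](O)CC1(C)C
F5 | step 4 | ethyl (2E,4E)-5-[(1R,4R)-4-(benzoyloxy)-2,6,6-trimethylcyclohex-2-en-1-yl]-3-methylpenta-2,4-dienoate | CCOC(=O)/C=C(C)/C=C/[C@H]1C(C)=C[C@H](OC(=O)c2ccccc2)CC1(C)C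
F6 | step 5 | (2E,4E)-5-[(1R,4R)-4-hydroxy-2,6,6-trimethylcyclohex-2-en-1-yl]-3-methylpenta-2,4-dienal | O=C/C=C(C)/C=C/[C@H]1C(C)=C[C@H](O)CC1(C)C
F7 | step 5 | (2E,4E,6E)-2,7-dimethylocta-2,4,6-triene-1,8-diol | OC/C(C)=C/C=C/C=C(\C)CO
F8 | step 5 | [(2E,4E,6E)-2,7-dimethylocta-2,4,6-triene-1,8-diyl]bis(triphenylphosphonium) dibromide | [Br-].[Br-].C(/C(C)=C/C=C/C=C(\C)C[P+](c1ccccc1)(c1ccccc1)c1ccccc1)[P+](c1ccccc1)(c1ccccc1)c1ccccc1
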